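**Plan**

- Numbering: ring A is C1–C6 (C1 quaternary, bearing C12H2OAc; C2 CH2; C3 CHOAc; C4 CHOH; C5 CMe2; C6 quaternary). C7 is the CH2 on C6; C8, C9 (on C1) and C10 (bearing CH3) form the cyclopropane; C11 is the CHOAc between C10 and C6.
- Enabling feature: C9 and C10 lie with C1, C6 and C11 in one five-membered ring. C8 is bonded to both and hangs from C6 through C7 on the ring face that also carries the C11 oxygen, so a C8 carbene equivalent on a C9=C10 cyclopentene closes a cyclopentane and the cyclopropane together.
- Cuts, in retrosynthetic order: C3–O and C4–O (cis-oxygenation of a C3=C4 alkene); C8–C9 and C8–C10 (C8 diazoalkane on C9=C10); C11–O (iodolactonisation); C6–C7 ([3,3] shift from a C10 acetate); C6=C11 (aldol); C1–C9 and C1–C12 (allylation and benzyloxymethylation of a ring A ketone).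
- Forward: ring A is bought as the dimethyl dione; the cyclopentenone is annulated across C1/C6; C7–C8 is shifted onto C6; the lactone is opened to the hydroxy tosylhydrazone; both cage rings close in one step; ring A is oxygenated last.
- Stereochemistry: C1 comes from an enantioselective palladium-catalysed decarboxylative allylation. It is relayed to C10–O (methyl addition anti to C12), C6 (suprafacial [3,3] shift), C11 (lactonisation syn to C7) and C8/C9/C10 (tether). C3 and C4 come from a Woodward cis-hydroxylation on the more hindered face of ring A.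

Key step: step 13

Assumption: enol carbonate 7 is taken to follow the facial preference of simple 2-alkylcyclohexanone enol carbonates, so that (R)-t-Bu-PHOX gives (R)-8 (the (S)-ligand would be used otherwise); pyrazoline 24 is drawn as the regioisomer with C8–C9 and N–C10 bonds, and the other regioisomer would give the same 25.

**Step 1**
Reactants: 1 2,2-dimethylcyclohexane-1,3-dione; 2 ethylene glycol
Product: 3 6,6-dimethyl-1,4-dioxaspiro[4.5]decan-7-one
Conditions: ethylene glycol (1.05 equiv), TsOH·H2O (cat.), benzene, reflux, Dean–Stark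
Reagents that add atoms: ethylene glycol (2), OCCO
Why: Acid-catalysed ketalisation with one equivalent of diol and removal of water should stop at the mono-ketal, because the remaining carbonyl is then flanked by a quaternary carbon and a spiro ketal; no stereocentre is formed.

**Step 2**
Reactants: 3 mono-ketal ketone; 4 benzyl chloromethyl ether
Product: 5 rac-8-[(benzyloxy)methyl]-6,6-dimethyl-1,4-dioxaspiro[4.5]decan-7-one
Conditions: LiN(i-Pr)2, THF, −78 °C; then 4, −78 → 0 °C
Reagents that add atoms: benzyl chloromethyl ether (4), ClCOCc1ccccc1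
Why: Lithium enolate alkylation at C1, the only enolisable position, with a reactive alpha-chloro ether installs C12; the new centre is racemic and is erased in step 3.

**Step 3**
Reactants: 5 benzyloxymethyl ketone; 6 allyl chloroformate
Product: 7 allyl 8-[(benzyloxy)methyl]-6,6-dimethyl-1,4-dioxaspiro[4.5]dec-7-en-7-yl carbonate
Conditions: KN(SiMe3)2, THF, −78 °C; then 6, −78 °C
Reagents that add atoms: allyl chloroformate (6), C=CCOC(=O)Cl
Why: O-Acylation of the single possible (tetrasubstituted) potassium enolate by a chloroformate at low temperature should give the enol carbonate before the enolate can expel benzyloxide; no stereocentre.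

**Step 4**
Reactants: 7 allyl enol carbonate
Product: 8 (R)-8-allyl-8-[(benzyloxy)methyl]-6,6-dimethyl-1,4-dioxaspiro[4.5]decan-7-one
Conditions: Pd2(dba)3 (2.5 mol %), (R)-t-Bu-PHOX (6 mol %), THF, 25 °C
Reagents that add atoms: none
Why: Decarboxylative asymmetric allylic alkylation (Tsuji allylation with a chiral zerovalent palladium phosphinooxazoline catalyst): ionisation and loss of CO2 give an allylpalladium enolate pair that recombines at C1 inside the chiral pocket, so the ligand sets the C1 quaternary centre as it does for 2-alkyl-6,6-dimethylcyclohexanone enol carbonates.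

**Step 5**
Reactants: 8 (R)-allyl ketone
Product: 9 (R)-8-[(benzyloxy)methyl]-6,6-dimethyl-8-(2-oxopropyl)-1,4-dioxaspiro[4.5]decan-7-one
Conditions: PdCl2 (cat.), Cu(OAc)2 (cat.), O2 (1 atm), DMA/H2O, 23 °C
Reagents that add atoms: water, O
Why: Tsuji–Wacker oxidation by divalent palladium with Markovnikov attack of water on the terminal alkene gives the methyl ketone, and the acetate-buffered copper co-catalyst keeps the medium mild enough for the ketal; C1 is untouched.

**Step 6**
Reactants: 9 1,4-diketone
Product: 10 bicyclic enone (cyclopentenone C6=C11–C10(=O)–C9H2 fused to ring A at C1–C6)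
Conditions: KOH, xylenes, 110 °C, Dean–Stark
Reagents that add atoms: none
Why: Intramolecular aldol condensation in which only the methyl ketone can enolise towards a five-membered ring (C11 onto C6), with dehydration pulling the reversible addition to the hindered C6 carbonyl forward; no new stereocentre.

**Step 7**
Reactants: 10 bicyclic enone; 11 methyllithium; 12 acetic anhydride
Product: 14 C10 acetate of the tertiary allylic alcohol (OAc syn to C12), via lithium alkoxide 13 (not isolated)
Conditions: MeLi, THF, −78 °C; then Ac2O, −78 → 0 °C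
Reagents that add atoms: methyllithium (11), [Li]C; acetic anhydride (12), CC(=O)OC(C)=O
Why: 1,2-Addition of methyllithium to the cyclopentenone carbonyl is expected from the face opposite the freely rotating C1 CH2OBn group (the C2 methylene on the other face is tied back in the ring A chair), which places the C10 oxygen syn to C12, and acylation of the lithium alkoxide in the same flask avoids handling the ionisable tertiary allylic alcohol.

**Step 8**
Reactants: 14 C10 acetate
Product: 17 C6 acetic acid (CH2CO2H on C6 syn to C12; C10=C11), via silyl ketene acetal 15 (not isolated), via trimethylsilyl ester 16 (not isolated)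
Conditions: LiN(i-Pr)2, Me3SiCl, Et3N, THF, −78 °C, then 65 °C; aq NaOH, then citric acid to pH 4, 0 °C
Reagents that add atoms: none
Why: Ireland–Claisen rearrangement: the acetate is enolised in the presence of Me3SiCl to the silyl ketene acetal, whose [3,3] shift is suprafacial, so C7 arrives at C6 on the face that carried the C10–O bond (syn to C12), which fixes the C6 quaternary centre and makes ring A cis-fused to the five-membered ring.

**Step 9**
Reactants: 17 C6 acetic acid
Product: 18 iodolactone (lactone oxygen on C11 syn to C7; iodine on C10 anti)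
Conditions: I2, KI, NaHCO3, THF/H2O, 0 °C, dark
Reagents that add atoms: iodine, II
Why: Kinetic iodolactonisation in which the carboxylate closes 5-exo at C11 onto the iodonium of C10=C11 to give the cis-fused butyrolactone (the 6-endo path to the methyl-bearing C10 would need a bridged lactone reaching across the ring), so the C11–O bond is necessarily syn to C7.

**Step 10**
Reactants: 18 iodolactone
Product: 19 unsaturated lactone (C9=C10)
Conditions: DBU, toluene, 80 °C
Reagents that add atoms: none
Why: E2 dehydroiodination of the tertiary iodide by an amidine base, in which the only antiperiplanar ring hydrogen is on C9 (the C11 hydrogen is syn to iodine), giving the more substituted endocyclic C9=C10 alkene.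

**Step 11**
Reactants: 19 unsaturated lactone
Product: 20 lactol (anomeric mixture at C8)
Conditions: i-Bu2AlH, CH2Cl2, −78 °C; aq potassium sodium tartrate (KNaC4H4O6)
Reagents that add atoms: none
Why: Partial reduction of a lactone by i-Bu2AlH at −78 °C stops at the aluminium hemiacetal, which gives the lactol on work-up; ketal, benzyl ether and alkene are inert.

**Step 12**
Reactants: 20 lactol; 21 p-toluenesulfonyl hydrazide
Product: 22 hydroxy aldehyde tosylhydrazone (C11–OH syn to the C7 arm; C9=C10)
Conditions: TsNHNH2, MeOH, 23 °C
Reagents that add atoms: p-toluenesulfonyl hydrazide (21), Cc1ccc(cc1)S(=O)(=O)NN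
Why: Condensation of the open hydroxy aldehyde tautomer of the lactol with the sulfonyl hydrazide gives the (E)-tosylhydrazone and frees the C11 carbinol; no stereocentre changes.

**Step 13**
Reactants: 22 hydroxy aldehyde tosylhydrazone
Product: 25 cage alcohol (free C11–OH; C4 ketal; C12–OBn), via diazoalkane 23 (not isolated), via pyrazoline 24 (not isolated)
Conditions: K2CO3, 1,4-dioxane, 110 °C; filter; hν (350 nm, Pyrex), 23 °C
Reagents that add atoms: none
Why: K2CO3 deprotonates the tosylhydrazone and at 110 °C the salt loses p-toluenesulfinate (Bamford–Stevens fragmentation) to the C8 diazoalkane 23, which adds as a 1,3-dipole suprafacially across C9=C10 to the bridged 1-pyrazoline 24; irradiation then expels N2 and the C8/C10 1,3-diradical collapses to the cyclopropane. The closest known reaction type is the intramolecular diazoalkane–alkene cycloaddition of alkenyl tosylhydrazone salts followed by photochemical denitrogenation of the 1-pyrazoline. The cyclopentane C6–C7–C8–C9–C1 closes in the cycloaddition by a 5-exo-type attack of C8 on C9 (the geometry of the 2-(cyclopent-3-enyl)ethyl to 2-norbornyl closure), and the cyclopropane C8–C9–C10 closes by contraction of the five-membered azo ring through the new C8–C10 bond. C8, C9 and C10 are all set by the tether: C7 sits on the upper face of the cyclopentene, where the Claisen step placed it, so both new bonds to C8 form on that face and the C10 methyl and C9 hydrogen are turned outwards. The step needs facial selectivity, secured because only the C7 face is within reach, and it needs cycloaddition to outrun nitrogen loss to the carbene (1,2-hydrogen shift from C7, O–H insertion at C11), which should hold because the diazoalkane is released slowly under basic conditions with the alkene four bonds away; the diradical cannot open to an alkene without a bridgehead double bond.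

**Step 14**
Reactants: 25 cage alcohol
Product: 26 cage hydroxy ketone (C4=O)
Conditions: PPTS (cat.), acetone/H2O, 55 °C
Reagents that add atoms: water, O
Why: Mild acid-catalysed ketal hydrolysis frees the C4 ketone, and pyridinium tosylate is too weak an acid to ionise the neopentyl cyclopropylcarbinol at C11.

**Step 15**
Reactants: 26 cage hydroxy ketone; 21 p-toluenesulfonyl hydrazide
Product: 27 C4 tosylhydrazone
Conditions: TsNHNH2, MeOH, 60 °C
Reagents that add atoms: p-toluenesulfonyl hydrazide (21), Cc1ccc(cc1)S(=O)(=O)NN
Why: Tosylhydrazone formation at a ketone hindered on one side only, with the sulfonamide nitrogen settling anti to C5 and therefore syn to the C3 methylene that is deprotonated next.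

**Step 16**
Reactants: 27 C4 tosylhydrazone
Product: 29 C3=C4 alkene (C11–OH; C12–OBn), via vinyllithium 28 (not isolated)
Conditions: MeLi (11, 4 equiv), Et2O/THF, 0 → 23 °C; then H2O
Reagents that add atoms: none
Why: Shapiro reaction: excess methyllithium removes the OH, NH and syn C3 protons (C5 is quaternary, so only one regioisomer is possible), loss of sulfinate and N2 gives the C4 vinyllithium, and water protonates it to the alkene, as in the conversion of 4,4-dimethyl-3-keto steroids into 2-enes.

**Step 17**
Reactants: 29 C3=C4 alkene benzyl ether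
Product: 30 C11,C12-diol
Conditions: Na, NH3 (l), THF, −78 °C; then NH4Cl
Reagents that add atoms: none
Why: Dissolving-metal cleavage of the benzyl ether leaves the isolated disubstituted alkene and the unconjugated cyclopropane untouched, which hydrogenolysis would not guarantee.

**Step 18**
Reactants: 30 diol; 12 acetic anhydride
Product: 31 C11,C12-diacetate
Conditions: Ac2O, pyridine, DMAP, CH2Cl2, 23 °C
Reagents that add atoms: acetic anhydride (12), CC(=O)OC(C)=O
Why: Acylation under nucleophilic catalysis by 4-(dimethylamino)pyridine esterifies both the primary C12 and the hindered secondary C11 hydroxyl; no stereocentre is affected.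

**Step 19**
Reactants: 31 diacetate
Product: 33 CNP0197219.1, via iodo acetate 32 (not isolated)
Conditions: I2, AgOAc, AcOH, 23 °C; then H2O (wet AcOH), 90 °C
Reagents that add atoms: silver acetate, CC(=O)[O-].[Ag+]; water, O
Why: Woodward cis-hydroxylation: iodonium forms on the less hindered lower face of ring A (the upper face carries the axial C12 on C1 and an axial methyl on C5), acetate opens it trans-diaxially at C3, the C3 acetoxy group displaces the axial C4 iodide with silver assistance to a cis-fused acetoxonium ion on the upper face, and water opens that ion to the axial ester and equatorial alcohol, so C3–OAc and C4–OH are both set syn to C12 as in the target.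

**Compound list**

1 | 2,2-dimethylcyclohexane-1,3-dione | CC1(C)C(=O)CCCC1=O | starting material
2 | ethylene glycol | OCCO | starting material
3 | 6,6-dimethyl-1,4-dioxaspiro[4.5]decan-7-one | CC1(C)C(=O)CCCC12OCCO2 | intermediate
4 | benzyl chloromethyl ether | ClCOCc1ccccc1 | starting material
5 | rac-8-[(benzyloxy)methyl]-6,6-dimethyl-1,4-dioxaspiro[4.5]decan-7-one | O=C1C(COCc2ccccc2)CCC3(OCCO3)C1(C)C | intermediate
6 | allyl chloroformate | C=CCOC(=O)Cl | starting material
7 | allyl 8-[(benzyloxy)methyl]-6,6-dimethyl-1,4-dioxaspiro[4.5]dec-7-en-7-yl carbonate | C=CCOC(=O)OC1=C(COCc2ccccc2)CCC3(OCCO3)C1(C)C | intermediate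
8 | (R)-8-allyl-8-[(benzyloxy)methyl]-6,6-dimethyl-1,4-dioxaspiro[4.5]decan-7-one | C(OCc1ccccc1)[C@]2(CC=C)CCC3(OCCO3)C(C)(C)C2=O | intermediate
9 | (R)-8-[(benzyloxy)methyl]-6,6-dimethyl-8-(2-oxopropyl)-1,4-dioxaspiro[4.5]decan-7-one | C(OCc1ccccc1)[C@]2(CC(C)=O)CCC3(OCCO3)C(C)(C)C2=O | intermediate
10 | bicyclic enone: ring A (C4 dioxolane, C5 CMe2) fused at C1–C6 to a cyclopentenone C6=C11–C10(=O)–C9H2; C1 bears CH2OBn | C(OCc3ccccc3)[C@]12CCC4(OCCO4)C(C)(C)C1=CC(=O)C2 | intermediate
11 | methyllithium | [Li]C | starting material
12 | acetic anhydride | CC(=O)OC(C)=O | starting material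
13 | lithium C10 alkoxide (C10 bears CH3 and OLi, oxygen syn to C12; C6=C11) | C(OCc3ccccc3)[C@]12CCC4(OCCO4)C(C)(C)C1=C[C@](C)(O[Li])C2 | intermediate
14 | C10 tertiary allylic acetate (OAc syn to C12; C6=C11) | C(OCc3ccccc3)[C@]12CCC4(OCCO4)C(C)(C)C1=C[C@](C)(OC(C)=O)C2 | intermediate
15 | trimethylsilyl ketene acetal of 14 | C(OCc3ccccc3)[C@]12CCC4(OCCO4)C(C)(C)C1=C[C@](C)(OC(=C)O[Si](C)(C)C)C2 | intermediate
16 | trimethylsilyl ester of 17 | C(OCc4ccccc4)[C@]12CCC5(OCCO5)C(C)(C)[C@@]1(CC(=O)O[Si](C)(C)C)C=C(C)C2 | intermediate
17 | C6 acetic acid (CH2CO2H on C6 syn to C12; C10=C11, CH3 on C10) | C(OCc4ccccc4)[C@]12CCC5(OCCO5)C(C)(C)[C@@]1(CC(=O)O)C=C(C)C2 | intermediate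
18 | iodolactone (C8(=O)–O–C11, oxygen syn to C7; C10 bears CH3 and iodine, iodine anti to the lactone oxygen) | C(OCc4ccccc4)[C@]12CCC5(OCCO5)C(C)(C)[C@]13CC(=O)O[C@@H]3[C@@](C)(I)C2 | intermediate
19 | unsaturated lactone (C9=C10) | C(OCc4ccccc4)[C@]12CCC5(OCCO5)C(C)(C)[C@]13CC(=O)O[C@@H]3C(C)=C2 | intermediate
20 | lactol (C8 hemiacetal, both anomers) | C(OCc4ccccc4)[C@]12CCC5(OCCO5)C(C)(C)[C@]13CC(O)O[C@@H]3C(C)=C2 | intermediate
21 | p-toluenesulfonyl hydrazide | Cc1ccc(cc1)S(=O)(=O)NN | starting material
22 | hydroxy aldehyde (E)-tosylhydrazone (C6 bears CH2CH=NNHTs; C11–OH syn to that arm; C9=C10) | C(OCc4ccccc4)[C@]12CCC5(OCCO5)C(C)(C)[C@@]1(C/C=N/NS(=O)(=O)c6ccc(C)cc6)[C@H](O)C(C)=C2 | intermediate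
23 | C8 diazoalkane | C(OCc4ccccc4)[C@]12CCC5(OCCO5)C(C)(C)[C@@]1(CC=[N+]=[N-])[C@H](O)C(C)=C2 | intermediate
24 | bridged 1-pyrazoline (C8–C9 bond; N=N links C8 and C10) | C(OCc4ccccc4)[C@]12CCC5(OCCO5)C(C)(C)[C@]13C[C@@H]6[C@H]2[C@](N=N6)(C)[C@H]3O | intermediate
25 | cage alcohol (C11–OH free, C4 dioxolane, C12–OBn) | C(OCc4ccccc4)[C@]12CCC5(OCCO5)C(C)(C)[C@]13C[C@@H]1[C@H]2[C@]1(C)[C@H]3O | intermediate
26 | cage hydroxy ketone (C4=O) | C(OCc4ccccc4)[C@]12CCC(=O)C(C)(C)[C@]13C[C@@H]1[C@H]2[C@]1(C)[C@H]3O | intermediate
27 | C4 tosylhydrazone (sulfonamide nitrogen syn to C3) | C(OCc4ccccc4)[C@]12CCC(=NNS(=O)(=O)c5ccc(C)cc5)C(C)(C)[C@]13C[C@@H]1[C@H]2[C@]1(C)[C@H]3O | intermediate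
28 | C4 vinyllithium, lithium C11 alkoxide | C(OCc4ccccc4)[C@]12CC=C([Li])C(C)(C)[C@]13C[C@@H]1[C@H]2[C@]1(C)[C@H]3O[Li] | intermediate
29 | C3=C4 alkene (C11–OH, C12–OBn) | C(OCc4ccccc4)[C@]12CC=CC(C)(C)[C@]13C[C@@H]1[C@H]2[C@]1(C)[C@H]3O | intermediate
30 | C11,C12-diol with C3=C4 | OC[C@]12CC=CC(C)(C)[C@]13C[C@@H]1[C@H]2[C@]1(C)[C@H]3O | intermediate
31 | C11,C12-diacetate with C3=C4 | CC(=O)OC[C@]12CC=CC(C)(C)[C@]13C[C@@H]1[C@H]2[C@]1(C)[C@H]3OC(C)=O | intermediate
32 | trans-diaxial C3 acetate, C4 iodide (OAc syn, iodine anti to C12) | CC(=O)OC[C@]12C[C@H](OC(C)=O)[C@@H](I)C(C)(C)[C@]13C[C@@H]1[C@H]2[C@]1(C)[C@H]3OC(C)=O | intermediate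
33 | CNP0197219.1 | CC(=O)OC[C@]12C[C@H](OC(C)=O)[C@H](O)C(C)(C)[C@]13C[C@@H]1[C@H]2[C@]1(C)[C@H]3OC(C)=O | target

**Step count and risks**

Total steps: 19. Longest linear sequence: 19 steps (1 to 33); every other component is purchased.

Step 13 (cage closure). The diazoalkane may lose nitrogen thermally before the dipole has added to the trisubstituted, unactivated C9=C10 bond, so that carbene-derived products (1,2-hydrogen shift to a C7=C8 vinyl group, O–H insertion at C11 to a tetrahydrofuran) take over. The fallback replaces the dipole by a zinc carbenoid and sets out from lactol 20. Condensation with hydrazine hydrate (EtOH, 23 °C) would give the free hydroxy hydrazone F1. Treatment with I2 and Et3N (Et2O, 0 °C) would convert it, with loss of nitrogen, into the 1,1-diiodide F2. Et2Zn (CH2Cl2, 0 → 23 °C) would then form the C11 zinc alkoxide and, by iodine–zinc exchange, the alpha-iodoalkylzinc carbenoid at C8. The alkoxide holds the carbenoid on the upper face of the allylic alcohol, and intramolecular Simmons–Smith cyclopropanation of C9=C10 would give cage alcohol 25, where the route resumes.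

Step 8 (Ireland–Claisen). The silyl ketene acetal of the tertiary allylic acetate may ionise or eliminate to a diene faster than the [3,3] shift can form the C6–C7 bond between two quaternary carbons. The fallback is a neutral, thermal Claisen variant and sets out from enone 10. Methyllithium addition with an aqueous NH4Cl quench would give the tertiary allylic alcohol F3. Heating with N,N-dimethylacetamide dimethyl acetal (xylene, 140 °C; Eschenmoser–Claisen rearrangement, same suprafacial transfer) would give the dimethylamide F4. Iodolactonisation of the amide (I2, THF/H2O, 23 °C), which runs through the iminium lactone and releases dimethylamine, would give iodolactone 18, so the route is rejoined one step further on.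

Step 19 (Woodward cis-hydroxylation). Displacement of the neopentyl C4 iodide by the neighbouring acetate may be outrun by migration of a C5 methyl group, or the iodonium may form or open without face and site control, so that the cis-hydroxy acetate does not form cleanly. The fallback oxygenates stepwise and inverts C4 by oxidation and reduction, setting out from diacetate 31. Epoxidation with mCPBA (CH2Cl2, 0 °C) on the lower face would give epoxide F5. Trans-diaxial opening at C3 with acetate (NaOAc, AcOH, 80 °C) would give the C3 axial acetate, C4 axial alcohol F6. Dess–Martin periodinane (CH2Cl2, 23 °C) would give the acetoxy ketone F7. Reduction with NaBH4 and CeCl3·7H2O (MeOH, −40 °C), with hydride entering axially from the lower face, would give the equatorial C4 alcohol, that is target 33.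

**Further compounds**

F1 | step 13 | hydroxy aldehyde hydrazone (C6 bears CH2CH=NNH2; C11–OH; C9=C10) | C(OCc4ccccc4)[C@]12CCC5(OCCO5)C(C)(C)[C@@]1(C/C=N/N)[C@H](O)C(C)=C2
F2 | step 13 | C8 1,1-diiodide (C6 bears CH2CHI2; C11–OH; C9=C10) | C(OCc4ccccc4)[C@]12CCC5(OCCO5)C(C)(C)[C@@]1(CC(I)I)[C@H](O)C(C)=C2
F3 | step 8 | C10 tertiary allylic alcohol (OH syn to C12; C6=C11) | C(OCc3ccccc3)[C@]12CCC4(OCCO4)C(C)(C)C1=C[C@](C)(O)C2
F4 | step 8 | C6 N,N-dimethylacetamide (CH2CONMe2 on C6 syn to C12; C10=C11) | C(OCc4ccccc4)[C@]12CCC5(OCCO5)C(C)(C)[C@@]1(CC(=O)N(C)C)C=C(C)C2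
F5 | step 19 | C3,C4-epoxide on the face anti to C12 | CC(=O)OC[C@]12C[C@H]4O[C@H]4C(C)(C)[C@]13C[C@@H]1[C@H]2[C@]1(C)[C@H]3OC(C)=O
F6 | step 19 | C3 axial acetate, C4 axial alcohol (trans) | CC(=O)OC[C@]12C[C@H](OC(C)=O)[C@@H](O)C(C)(C)[C@]13C[C@@H]1[C@H]2[C@]1(C)[C@H]3OC(C)=O
F7 | step 19 | C3 acetoxy C4 ketone | CC(=O)OC[C@]12C[C@H](OC(C)=O)C(=O)C(C)(C)[C@]13C[C@@H]1[C@H]2[C@]1(C)[C@H]3OC(C)=O
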